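**Retrosynthetic overview**

- The strategy rests on one feature: ring A (the phenol ring, C1–OH, C2–O) carries bromine on all four remaining carbons C3, C4, C5 and C6, whereas ring B carries one bromine at C2' and hydrogen at C4', para to the ether oxygen.
- C4'–H is traced back to C4'–NO2 (reduction, diazotisation, hypophosphorous acid), so the nitro group is a traceless para blocker and deactivator of ring B.
- The four C–Br bonds of ring A (C3–Br, C4–Br, C5–Br, C6–Br) are cut back to C–H: exhaustive bromination of 2-(2-bromo-4-nitrophenoxy)phenol.
- The diaryl ether bond C2–O–C1' comes from catechol and 2-bromo-1-fluoro-4-nitrobenzene by nucleophilic aromatic substitution, which also fixes the single bromine of ring B.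
- No ring is formed at any stage; both benzene rings are purchased.

Key step: step 2

Remark on the chemistry: the target has no stereocentre and the diaryl ether rotates freely, so it is achiral and the request for a single enantiomer imposes no stereochemical task. Catechol, 2-bromo-1-fluoro-4-nitrobenzene and bromine are taken as commercial.

**Route**

Step 1
Reactants: 1 catechol (3 equiv); 2 2-bromo-1-fluoro-4-nitrobenzene
Product: 3 2-(2-bromo-4-nitrophenoxy)phenol
Conditions: K2CO3 (1.2 equiv), DMF, N2, rt → 50 °C; dil. HCl work-up, water washes to remove excess catechol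
Reagents that add atoms: none
Why: Nucleophilic aromatic substitution through a Meisenheimer complex: the catechol monoanion displaces fluoride para to the nitro group, the bromine meta to nitro is not activated, and excess catechol together with the hindered, less nucleophilic mono-ether phenoxide should hold the reaction at mono-arylation.

Step 2
Reactants: 3 2-(2-bromo-4-nitrophenoxy)phenol; 4 bromine
Product: 6 3,4,5,6-tetrabromo-2-(2-bromo-4-nitrophenoxy)phenol, via ring-A 4,6-dibromide 5 (not isolated)
Conditions: Br2 (2.2 equiv), dry ClCH2CH2Cl, 0 °C → rt; then Fe powder (0.1 equiv), Br2 (4 equiv), 60 °C; aq. NaHSO3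
Reagents that add atoms: bromine (4), BrBr
Why: Electrophilic aromatic substitution four times over on ring A: the free C1–OH should send the first two bromines quickly and without catalyst to C4 (para) and C6 (ortho), giving 5, after which bromine activated by FeBr3 (formed in the flask from iron) attacks the remaining C5 and C3, which are para and ortho to the ether oxygen on C2. Where direct attack is slow, ipso bromination at C4 or C6 gives 4,4- or 6,6-dibromocyclohexadienones whose acid-promoted 1,2-bromine shift and rearomatisation place bromine on the neighbouring C–H, so both channels converge on the same perbromide, and the bisulfite quench returns any residual bromodienone to the phenol. The closest known reaction type is the exhaustive bromination of phenol to pentabromophenol, and of catechol and its monoethers to the tetrabromides, with bromine and an iron or aluminium halide. No ring is closed and no stereocentre is created. The selectivity needed is ring A over C6'–H of ring B; it is secured by the para-nitro group and the C2' bromine, which make ring B far less nucleophilic than a ring with a free hydroxyl and leave it no dienone pathway, and it is supported by using FeBr3 and not AlBr3 at moderate temperature. Within ring A no regiochemical question arises because every C–H is replaced.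

Step 3
Reactants: 6 3,4,5,6-tetrabromo-2-(2-bromo-4-nitrophenoxy)phenol
Product: 7 2-(4-amino-2-bromophenoxy)-3,4,5,6-tetrabromophenol
Conditions: Fe powder (5 equiv), AcOH/EtOH 1:3, 70 °C
Reagents that add atoms: none
Why: Béchamp-type dissolving-metal reduction of the nitroarene to the aniline by electron transfer from iron in acid, a method that should leave the five aryl C–Br bonds untouched, unlike catalytic hydrogenation.

Step 4
Reactants: 7 2-(4-amino-2-bromophenoxy)-3,4,5,6-tetrabromophenol
Product: 9 3,4,5,6-tetrabromo-2-(2-bromophenoxy)phenol, via arenediazonium hydrogen sulfate 8 (not isolated)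
Conditions: NaNO2 (1.05 equiv), H2SO4, AcOH, 0–5 °C; then 50% aq. H3PO2 (10 equiv), Cu2O (cat.), 0 °C → rt
Reagents that add atoms: sodium nitrite, [Na+].[O-]N=O, and sulfuric acid, OS(=O)(=O)O (they supply only the diazonium nitrogen and the counter-ion of 8; no heavy atom of theirs remains in 9)
Why: Diazotisation followed by hydrodediazoniation, a radical chain in which the aryl radical formed from the diazonium ion at C4' abstracts hydrogen from the P–H bond of hypophosphorous acid; ring A has no free position for azo coupling, and nitrite is held at one equivalent in strong acid so that N-nitrosation of the amine outruns any attack on the bromophenol ring.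

**Compound list**

1 | catechol (benzene-1,2-diol) | Oc1ccccc1O | starting material
2 | 2-bromo-1-fluoro-4-nitrobenzene | Fc1ccc(cc1Br)[N+](=O)[O-] | starting material
3 | 2-(2-bromo-4-nitrophenoxy)phenol | Oc1ccccc1Oc1ccc(cc1Br)[N+](=O)[O-] | intermediate
4 | bromine | BrBr | starting material
5 | 4,6-dibromo-2-(2-bromo-4-nitrophenoxy)phenol | Oc1c(Br)cc(Br)cc1Oc1ccc(cc1Br)[N+](=O)[O-] | intermediate (not isolated)
6 | 3,4,5,6-tetrabromo-2-(2-bromo-4-nitrophenoxy)phenol | Oc1c(Br)c(Br)c(Br)c(Br)c1Oc1ccc(cc1Br)[N+](=O)[O-] | intermediate
7 | 2-(4-amino-2-bromophenoxy)-3,4,5,6-tetrabromophenol | Oc1c(Br)c(Br)c(Br)c(Br)c1Oc1ccc(N)cc1Br | intermediate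
8 | 3-bromo-4-(2,3,4,5-tetrabromo-6-hydroxyphenoxy)benzenediazonium hydrogen sulfate | Oc1c(Br)c(Br)c(Br)c(Br)c1Oc1ccc(cc1Br)[N+]#N.OS(=O)(=O)[O-] | intermediate (not isolated)
9 | 3,4,5,6-tetrabromo-2-(2-bromophenoxy)phenol | Oc1c(Br)c(Br)c(Br)c(Br)c1Oc1ccccc1Br | target

**Totals**

Total step count: 4. Longest linear sequence: 4 steps (1 → 3 → 6 → 7 → 9).

**Steps most likely to fail**

1. Step 2.
   - What may go wrong: the third and fourth brominations may stall on the increasingly deactivated ring A. The forcing conditions may instead carry bromination over to C6' of ring B. Ipso attack at C2 may lead to oxidative loss of the aryloxy group.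
   - Fallback, from 1 back to 6: catechol 1 is perbrominated with excess bromine 4 in acetic acid at room temperature, which needs no Lewis acid because both hydroxyls activate, to give 3,4,5,6-tetrabromobenzene-1,2-diol F1. An excess of F1 is then used as the nucleophile in the substitution of fluoride in 2 (K2CO3, DMF, 80 °C). This should give 6 directly, so that ring B never meets bromine.

2. Step 4.
   - What may go wrong: nitrous acid may attack the free polybromophenol ring (ipso-nitrosation with loss of bromine, as in the Zincke nitration) in competition with N-nitrosation. The diazonium ion may also be hydrolysed or coupled before it is reduced.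
   - Fallback, from 6 back to 9: the phenol is masked first. O-Methylation of 6 (MeI, K2CO3, acetone, reflux) should give 1,2,3,4-tetrabromo-5-(2-bromo-4-nitrophenoxy)-6-methoxybenzene F2. Reduction with Fe in AcOH/EtOH should give 3-bromo-4-(2,3,4,5-tetrabromo-6-methoxyphenoxy)aniline F3. Diazotisation (NaNO2, H2SO4, AcOH, 0 °C) to 3-bromo-4-(2,3,4,5-tetrabromo-6-methoxyphenoxy)benzenediazonium hydrogen sulfate F4, followed by H3PO2 reduction, should give 1,2,3,4-tetrabromo-5-(2-bromophenoxy)-6-methoxybenzene F5. Cleavage of the methyl ether with BBr3 (CH2Cl2, −78 °C → rt, aqueous work-up) then returns to 9.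

3. Step 1.
   - What may go wrong: double arylation of catechol, and air oxidation of the catecholate to quinone-derived tar.
   - Fallback, from 2 back to 3: commercial 2-methoxyphenol (guaiacol, COc1ccccc1O) is used in place of catechol in the substitution of 2 (K2CO3, DMF, 60 °C) to give 2-bromo-1-(2-methoxyphenoxy)-4-nitrobenzene F6. Demethylation with BBr3 (CH2Cl2, −78 °C → rt, aqueous work-up) then returns to 3.

**Further compounds**

F1 | step 2 | 3,4,5,6-tetrabromobenzene-1,2-diol | Oc1c(O)c(Br)c(Br)c(Br)c1Br
F2 | step 4 | 1,2,3,4-tetrabromo-5-(2-bromo-4-nitrophenoxy)-6-methoxybenzene | COc1c(Br)c(Br)c(Br)c(Br)c1Oc1ccc(cc1Br)[N+](=O)[O-]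
F3 | step 4 | 3-bromo-4-(2,3,4,5-tetrabromo-6-methoxyphenoxy)aniline | COc1c(Br)c(Br)c(Br)c(Br)c1Oc1ccc(N)cc1Br
F4 | step 4 | 3-bromo-4-(2,3,4,5-tetrabromo-6-methoxyphenoxy)benzenediazonium hydrogen sulfate | COc1c(Br)c(Br)c(Br)c(Br)c1Oc1ccc(cc1Br)[N+]#N.OS(=O)(=O)[O-]
F5 | step 4 | 1,2,3,4-tetrabromo-5-(2-bromophenoxy)-6-methoxybenzene | COc1c(Br)c(Br)c(Br)c(Br)c1Oc1ccccc1Br
F6 | step 1 | 2-bromo-1-(2-methoxyphenoxy)-4-nitrobenzene | COc1ccccc1Oc1ccc(cc1Br)[N+](=O)[O-]
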